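## Retrosynthetic overview

- Target ⇐ removal of nine benzyl ethers ⇐ outer C3–aryl bond by decarboxylative arylation trans to the C2 aryl group, and C4–styryl bond by Heck reaction ⇐ methyl trans-2-aryl-4-bromo-2,3-dihydrobenzofuran-3-carboxylate.
- The strategy rests on the outer dihydrofuran ring (O1, C2, C3, C3a, C7a, fused to ring A). It is a chroman-4-one ring without its carbonyl carbon, and C2 carries ring B as C2 of a flavanone carries its aryl group. Hence the ester ⇐ Wolff ring contraction of a 5-bromo-3-diazoflavanone (C3–C3a bond by 1,2-shift of the ring A carbon) ⇐ flavanone ⇐ 2'-hydroxychalcone ⇐ inner-ring 7-carbaldehyde + ring A 2-hydroxyacetophenone.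
- The inner dihydrobenzofuran (O1', C2', C3' on ring B) shows the same pattern and is built first by the same four operations on a simple nitrile-masked flavanone: oxa-Michael closure, diazo transfer, ring contraction, decarboxylative arylation.
- Ring order: inner pyranone, inner dihydrofuran, outer pyranone, outer dihydrofuran. C2' and C2 come from catalytic oxa-Michael additions; C3' and C3 from radical arylation trans to the neighbouring aryl group.

Key step: step 17

Remarks on the chemistry (assumptions):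
- All nine phenols are carried as benzyl ethers, not methyl ethers. Exhaustive O-demethylation with boron tribromide is expected to destroy the acid-labile 4-styryl-2-aryl-dihydrobenzofuran array, whereas aryl benzyl ethers can be cleaved at −78 °C without hydrogenation.
- The sense of induction of the cinchona thiourea is assumed (quinidine series gives 2S). If it proves opposite, the quinine-derived pseudoenantiomer is used in steps 6 and 15.
- The Wolff products are drawn as the trans (2S,3S) acid and ester. A C3 epimer may accompany them; both converge in the radical arylation.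
- Abbreviation: Ar* = (2S,3S)-4-(benzyloxy)-2-[2,4-bis(benzyloxy)phenyl]-3-[3,5-bis(benzyloxy)phenyl]-2,3-dihydro-1-benzofuran-7-yl (the inner dihydrobenzofuran, bonded through ring B).

## Route

**Step 1**
Reactants: 1 4-(benzyloxy)-2-hydroxybenzaldehyde
Product: 3 4-(benzyloxy)-2-hydroxybenzonitrile, via aldoxime 2 (not isolated)
Conditions: NH2OH·HCl, DMSO, 100 °C
Reagents that add atoms: hydroxylamine hydrochloride, NO.Cl
Why: One-pot oximation and thermal dehydration of the aldoxime turns the aldehyde into a nitrile, which masks this carbon (the later C7' formyl group) through the base, light and organozinc steps.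

**Step 2**
Reactants: 3 4-(benzyloxy)-2-hydroxybenzonitrile
Product: 4 4-(benzyloxy)-3-formyl-2-hydroxybenzonitrile
Conditions: MgCl2, Et3N, (CH2O)n, MeCN, reflux
Reagents that add atoms: paraformaldehyde (as formaldehyde), C=O
Why: Magnesium-mediated ortho-formylation delivers formaldehyde inside the magnesium phenoxide chelate, so only the free position ortho to the hydroxyl (C3, between OH and OBn) should be formylated.

**Step 3**
Reactants: 4 4-(benzyloxy)-3-formyl-2-hydroxybenzonitrile
Product: 5 4-(benzyloxy)-2-hydroxy-3-(1-hydroxyethyl)benzonitrile (racemic)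
Conditions: MeMgBr (3 equiv), THF, −78 → −20 °C; aq. NH4Cl
Reagents that add atoms: methylmagnesium bromide, C[Mg]Br
Why: Grignard addition to the aldehyde is much faster than to the aryl nitrile at low temperature (one equivalent is consumed by the phenol); the carbinol centre is racemic and is removed in step 4.

**Step 4**
Reactants: 5 4-(benzyloxy)-2-hydroxy-3-(1-hydroxyethyl)benzonitrile
Product: 6 3-acetyl-4-(benzyloxy)-2-hydroxybenzonitrile
Conditions: MnO2 (activated, excess), CH2Cl2, rt
Reagents that add atoms: none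
Why: Benzylic alcohol oxidation with MnO2 should give the hydrogen-bonded 2-hydroxyacetophenone without touching nitrile or benzyl ether.

**Step 5**
Reactants: 6 3-acetyl-4-(benzyloxy)-2-hydroxybenzonitrile; 7 2,4-bis(benzyloxy)benzaldehyde
Product: 8 (E)-4-(benzyloxy)-3-[3-[2,4-bis(benzyloxy)phenyl]prop-2-enoyl]-2-hydroxybenzonitrile
Conditions: KOH, EtOH/THF, 0 °C → rt; then AcOH to pH 6, 0 °C
Reagents that add atoms: none
Why: Claisen–Schmidt condensation; in strong base the product rests as the open chalcone phenoxide, and cold neutralisation should keep it from closing to racemic flavanone.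

**Step 6**
Reactants: 8 (E)-4-(benzyloxy)-3-[3-[2,4-bis(benzyloxy)phenyl]prop-2-enoyl]-2-hydroxybenzonitrile
Product: 9 (2S)-5-(benzyloxy)-2-[2,4-bis(benzyloxy)phenyl]-4-oxo-3,4-dihydro-2H-chromene-8-carbonitrile
Conditions: 9-amino(9-deoxy)epi-quinidine N-[3,5-bis(trifluoromethyl)phenyl]thiourea (10 mol%), toluene, −20 → 0 °C
Reagents that add atoms: none
Why: Catalytic asymmetric intramolecular oxa-Michael addition (6-endo-trig), in which the quinuclidine nitrogen activates the phenol and the thiourea binds the enone carbonyl, so the catalyst chooses the enone face and sets C2 as S; the weakly basic medium should not reopen the ring.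

**Step 7**
Reactants: 9 (2S)-5-(benzyloxy)-2-[2,4-bis(benzyloxy)phenyl]-4-oxo-3,4-dihydro-2H-chromene-8-carbonitrile
Product: 11 (2R)-5-(benzyloxy)-2-[2,4-bis(benzyloxy)phenyl]-3-diazo-4-oxo-3,4-dihydro-2H-chromene-8-carbonitrile, via trifluoroacetyl ketone 10 (not isolated)
Conditions: LiN(SiMe3)2, THF, −78 °C; CF3CO2CH2CF3, −78 °C; aq. NH4Cl; then MsN3, Et3N, H2O (1 equiv), MeCN, 0 °C → rt
Reagents that add atoms: methanesulfonyl azide, CS(=O)(=O)N=[N+]=[N-]; 2,2,2-trifluoroethyl trifluoroacetate (atoms kept in 10 only), O=C(OCC(F)(F)F)C(F)(F)F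
Why: Regitz-type deacylative diazo transfer: enolisation and C-trifluoroacetylation at −78 °C give the 1,3-diketone, which takes N2 from the sulfonyl azide with loss of the trifluoroacetyl group; the cold, short-lived enolate should not undergo retro-oxa-Michael opening, so C2 keeps its geometry (the descriptor becomes R only through the priority change at C3).

**Step 8**
Reactants: 11 (2R)-5-(benzyloxy)-2-[2,4-bis(benzyloxy)phenyl]-3-diazo-4-oxo-3,4-dihydro-2H-chromene-8-carbonitrile
Product: 13 (2S,3S)-4-(benzyloxy)-2-[2,4-bis(benzyloxy)phenyl]-7-cyano-2,3-dihydro-1-benzofuran-3-carboxylic acid, via ketene 12 (not isolated)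
Conditions: hν (365 nm LED), THF/H2O 10:1, degassed, rt
Reagents that add atoms: water, O
Why: Photochemical Wolff rearrangement with ring contraction: loss of N2 with 1,2-shift of ring B carbon C4a from the carbonyl carbon to C3 gives the ketene, which water traps as the acid; C2 is untouched, and the C3 configuration is of no consequence.

**Step 9**
Reactants: 14 1,3-bis(benzyloxy)-5-bromobenzene
Product: 16 [3,5-bis(benzyloxy)phenyl]zinc chloride (THF solution with LiCl), via arylmagnesium bromide 15 (not isolated)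
Conditions: Mg, LiCl, THF, rt; then ZnCl2, THF, 0 °C → rt
Reagents that add atoms: magnesium, [Mg]; zinc chloride, Cl[Zn]Cl
Why: LiCl-assisted magnesium insertion into the aryl bromide followed by transmetalation to zinc gives the arylzinc reagent used in steps 10 and 20.

**Step 10**
Reactants: 13 (2S,3S)-4-(benzyloxy)-2-[2,4-bis(benzyloxy)phenyl]-7-cyano-2,3-dihydro-1-benzofuran-3-carboxylic acid; 16 [3,5-bis(benzyloxy)phenyl]zinc chloride
Product: 18 (2S,3S)-4-(benzyloxy)-2-[2,4-bis(benzyloxy)phenyl]-3-[3,5-bis(benzyloxy)phenyl]-2,3-dihydro-1-benzofuran-7-carbonitrile, via redox-active ester 17 (not isolated)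
Conditions: N-hydroxytetrachlorophthalimide, DIC, DMAP (cat.), CH2Cl2, rt; solvent exchange; then NiCl2(dme) (20 mol%), 4,4'-di-tert-butyl-2,2'-bipyridine (40 mol%), 16 (3 equiv), THF/DMF, rt
Reagents that add atoms: N-hydroxytetrachlorophthalimide (atoms kept in 17 only), O=C1c2c(Cl)c(Cl)c(Cl)c(Cl)c2C(=O)N1O
Why: Nickel-catalysed decarboxylative Negishi-type arylation of a redox-active ester: single-electron reduction releases CO2 and a planar benzylic C3' radical, which the arylnickel species should capture on the face opposite the C2' aryl group, giving the trans (3S) diaryl product from either C3 epimer of 13; the nitrile is inert, which is why the formyl carbon is carried in this form.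

**Step 11**
Reactants: 18 (2S,3S)-4-(benzyloxy)-2-[2,4-bis(benzyloxy)phenyl]-3-[3,5-bis(benzyloxy)phenyl]-2,3-dihydro-1-benzofuran-7-carbonitrile
Product: 20 (2S,3S)-4-(benzyloxy)-2-[2,4-bis(benzyloxy)phenyl]-3-[3,5-bis(benzyloxy)phenyl]-2,3-dihydro-1-benzofuran-7-carbaldehyde (Ar*–CHO), via aldimine 19 (not isolated)
Conditions: i-Bu2AlH, CH2Cl2, −78 °C; then aq. potassium sodium tartrate, wet SiO2, rt
Reagents that add atoms: water, O
Why: Partial reduction of the aryl nitrile with i-Bu2AlH stops at the N-aluminated aldimine, which hydrolyses on work-up to the aldehyde; ethers and both stereocentres are unaffected.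

**Step 12**
Reactants: 21 5-bromobenzene-1,3-diol
Product: 22 1-(2-bromo-4,6-dihydroxyphenyl)ethan-1-one
Conditions: AcOH, BF3·OEt2, 90 °C
Reagents that add atoms: acetic acid, CC(=O)O
Why: Friedel–Crafts acylation of the resorcinol should occur para to one hydroxyl and ortho to the other (next to Br), the position between the two hydroxyls being disfavoured, to give the 2-hydroxyacetophenone of ring A.

**Step 13**
Reactants: 22 1-(2-bromo-4,6-dihydroxyphenyl)ethan-1-one
Product: 23 1-[4-(benzyloxy)-2-bromo-6-hydroxyphenyl]ethan-1-one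
Conditions: BnBr (1.05 equiv), K2CO3, acetone, reflux
Reagents that add atoms: benzyl bromide, BrCc1ccccc1
Why: Williamson ether synthesis, selective for the para hydroxyl because the ortho hydroxyl is hydrogen-bonded to the ketone.

**Step 14**
Reactants: 20 Ar*–CHO; 23 1-[4-(benzyloxy)-2-bromo-6-hydroxyphenyl]ethan-1-one
Product: 24 (E)-1-[4-(benzyloxy)-2-bromo-6-hydroxyphenyl]-3-Ar*-prop-2-en-1-one
Conditions: KOH, EtOH/THF, rt; then AcOH to pH 6, 0 °C
Reagents that add atoms: none
Why: Claisen–Schmidt condensation of a non-enolisable aldehyde; neither stereocentre of 20 carries an acidic hydrogen, so both should pass unchanged.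

**Step 15**
Reactants: 24 (E)-1-[4-(benzyloxy)-2-bromo-6-hydroxyphenyl]-3-Ar*-prop-2-en-1-one
Product: 25 (2S)-7-(benzyloxy)-5-bromo-2-Ar*-2,3-dihydro-4H-chromen-4-one
Conditions: 9-amino(9-deoxy)epi-quinidine N-[3,5-bis(trifluoromethyl)phenyl]thiourea (20 mol%), toluene/CH2Cl2, 0 °C
Reagents that add atoms: none
Why: The same catalytic asymmetric oxa-Michael closure (6-endo-trig) sets C2 as S under catalyst control; the C2 epimer, and any isomer arising from incomplete enantiopurity of 9, is a diastereomer of 25 and should be removable by chromatography.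

**Step 16**
Reactants: 25 (2S)-7-(benzyloxy)-5-bromo-2-Ar*-2,3-dihydro-4H-chromen-4-one
Product: 27 (2R)-7-(benzyloxy)-5-bromo-3-diazo-2-Ar*-2,3-dihydro-4H-chromen-4-one, via trifluoroacetyl ketone 26 (not isolated)
Conditions: LiN(SiMe3)2, THF, −78 °C; CF3CO2CH2CF3, −78 °C; aq. NH4Cl; then MsN3, Et3N, H2O (1 equiv), MeCN, 0 °C → rt
Reagents that add atoms: methanesulfonyl azide, CS(=O)(=O)N=[N+]=[N-]; 2,2,2-trifluoroethyl trifluoroacetate (atoms kept in 26 only), O=C(OCC(F)(F)F)C(F)(F)F
Why: Regitz-type deacylative diazo transfer as in step 7; enolisation is possible only at C3, the aryl bromide is inert to the amide base at −78 °C, and once the diazo group is in place no acidic hydrogen remains next to C2.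

**Step 17 (key step)**
Reactants: 27 (2R)-7-(benzyloxy)-5-bromo-3-diazo-2-Ar*-2,3-dihydro-4H-chromen-4-one
Product: 29 methyl (2S,3S)-6-(benzyloxy)-4-bromo-2-Ar*-2,3-dihydro-1-benzofuran-3-carboxylate, via ketene 28 (not isolated)
Conditions: hν (365 nm LED), MeOH/THF 1:1, degassed, rt
Reagents that add atoms: methanol, CO
Why: Excitation of the diazo ketone, which the pyranone ring holds s-cis, expels N2 with concerted 1,2-shift of ring A carbon C4a from the carbonyl carbon C4 to C3, and the resulting ketene is trapped by methanol as the ester. This is the photochemical Wolff ring contraction of a cyclic 2-diazo ketone, the closest precedent being the contraction of 3-diazochroman-4-ones to 2,3-dihydrobenzofuran-3-carboxylates. The outer dihydrofuran (O1, C2, C3, C3a, C7a) is closed not by a cyclisation but by this migration, which makes the C3–C3a bond while the former C4 leaves the ring as the ester carbon. The new C3 centre is set on protonation of the ester enol and should settle as the trans ester or a mixture, which does not matter because it is erased at the radical stage of step 20; C2 keeps the configuration from step 15 because no bond to it is touched. The step needs aryl migration to outrun 1,2-hydrogen shift from C2 (which would give the flavone) and O–H insertion into methanol. Direct irradiation without a metal carbenoid and the fixed s-cis geometry favour the concerted path, and 365 nm light should leave the aryl bromide and benzyl ethers untouched.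

**Step 18**
Reactants: 29 methyl (2S,3S)-6-(benzyloxy)-4-bromo-2-Ar*-2,3-dihydro-1-benzofuran-3-carboxylate; 30 1-(benzyloxy)-4-ethenylbenzene
Product: 31 methyl (2S,3S)-6-(benzyloxy)-4-[(E)-2-[4-(benzyloxy)phenyl]ethenyl]-2-Ar*-2,3-dihydro-1-benzofuran-3-carboxylate
Conditions: Pd2(dba)3 (2.5 mol%), P(t-Bu)3·HBF4 (10 mol%), Cy2NMe, 1,4-dioxane, 80 °C
Reagents that add atoms: none
Why: Mizoroki–Heck reaction (syn insertion, syn β-hydride elimination) should give the E-stilbene at the hindered bromide with a bulky electron-rich phosphine; it is placed after the photolysis, which a stilbene would not survive, and before the arylation, in which an aryl bromide would couple with the arylzinc.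

**Step 19**
Reactants: 31 methyl (2S,3S)-6-(benzyloxy)-4-[(E)-2-[4-(benzyloxy)phenyl]ethenyl]-2-Ar*-2,3-dihydro-1-benzofuran-3-carboxylate
Product: 32 (2S,3S)-6-(benzyloxy)-4-[(E)-2-[4-(benzyloxy)phenyl]ethenyl]-2-Ar*-2,3-dihydro-1-benzofuran-3-carboxylic acid
Conditions: LiOH, THF/MeOH/H2O, 40 °C; then dil. HCl to pH 4, 0 °C
Reagents that add atoms: lithium hydroxide (hydroxide oxygen), [Li+].[OH-]
Why: Saponification of the methyl ester; ring opening by loss of the aryloxide from the ester enolate would be the reverse of a 5-endo-trig closure and is not expected, and epimerisation at C3 is of no consequence.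

**Step 20**
Reactants: 32 (2S,3S)-6-(benzyloxy)-4-[(E)-2-[4-(benzyloxy)phenyl]ethenyl]-2-Ar*-2,3-dihydro-1-benzofuran-3-carboxylic acid; 16 [3,5-bis(benzyloxy)phenyl]zinc chloride
Product: 34 (2S,3S)-6-(benzyloxy)-4-[(E)-2-[4-(benzyloxy)phenyl]ethenyl]-3-[3,5-bis(benzyloxy)phenyl]-2-Ar*-2,3-dihydro-1-benzofuran (nonabenzyl ether of the target), via redox-active ester 33 (not isolated)
Conditions: N-hydroxytetrachlorophthalimide, DIC, DMAP (cat.), CH2Cl2, rt; solvent exchange; then NiCl2(dme) (20 mol%), 4,4'-di-tert-butyl-2,2'-bipyridine (40 mol%), 16 (3 equiv), THF/DMF, rt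
Reagents that add atoms: N-hydroxytetrachlorophthalimide (atoms kept in 33 only), O=C1c2c(Cl)c(Cl)c(Cl)c(Cl)c2C(=O)N1O
Why: Nickel-catalysed decarboxylative Negishi-type arylation as in step 10: the planar benzylic C3 radical should be arylated on the face opposite the C2 aryl group, setting C3 as S (trans); the neighbouring styryl group offers the radical only 4-exo or 5-endo cyclisation modes and should not interfere.

**Step 21**
Reactants: 34 nonabenzyl ether of the target
Product: 35 target, (2S,3S)-2-[(2S,3S)-2-(2,4-dihydroxyphenyl)-3-(3,5-dihydroxyphenyl)-4-hydroxy-2,3-dihydro-1-benzofuran-7-yl]-3-(3,5-dihydroxyphenyl)-4-[(E)-2-(4-hydroxyphenyl)ethenyl]-2,3-dihydro-1-benzofuran-6-ol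
Conditions: BCl3 (1 M in CH2Cl2, excess), C6HMe5 (excess), CH2Cl2, −78 °C; then MeOH, −78 °C → rt
Reagents that add atoms: none
Why: Lewis acid debenzylation in which pentamethylbenzene takes up the benzyl cations by Friedel–Crafts alkylation cleaves aryl benzyl ethers at −78 °C without hydrogenation, so the stilbene should survive; any reversible ionisation of the benzylic C2–O or C2'–O bonds should reclose to the trans rings because C3 and C3' are fixed.

## Compound list

1 | 4-(benzyloxy)-2-hydroxybenzaldehyde | O=Cc1ccc(OCc2ccccc2)cc1O | starting material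
2 | (E)-4-(benzyloxy)-2-hydroxybenzaldehyde oxime | O/N=C/c1ccc(OCc2ccccc2)cc1O | intermediate (not isolated)
3 | 4-(benzyloxy)-2-hydroxybenzonitrile | N#Cc1ccc(OCc2ccccc2)cc1O | intermediate
4 | 4-(benzyloxy)-3-formyl-2-hydroxybenzonitrile | N#Cc1ccc(OCc2ccccc2)c(C=O)c1O | intermediate
5 | 4-(benzyloxy)-2-hydroxy-3-(1-hydroxyethyl)benzonitrile (racemic) | CC(O)c1c(OCc2ccccc2)ccc(C#N)c1O | intermediate
6 | 3-acetyl-4-(benzyloxy)-2-hydroxybenzonitrile | CC(=O)c1c(OCc2ccccc2)ccc(C#N)c1O | intermediate
7 | 2,4-bis(benzyloxy)benzaldehyde | O=Cc1ccc(OCc2ccccc2)cc1OCc1ccccc1 | starting material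
8 | (E)-4-(benzyloxy)-3-[3-[2,4-bis(benzyloxy)phenyl]prop-2-enoyl]-2-hydroxybenzonitrile | N#Cc1ccc(OCc2ccccc2)c(C(=O)/C=C/c2ccc(OCc3ccccc3)cc2OCc2ccccc2)c1O | intermediate
9 | (2S)-5-(benzyloxy)-2-[2,4-bis(benzyloxy)phenyl]-4-oxo-3,4-dihydro-2H-chromene-8-carbonitrile | N#Cc1ccc(OCc2ccccc2)c2c1O[C@H](c1ccc(OCc3ccccc3)cc1OCc1ccccc1)CC2=O | intermediate
10 | 3-(trifluoroacetyl) derivative of 9 (C3 epimers/enol) | N#Cc1ccc(OCc2ccccc2)c2c1O[C@H](c1ccc(OCc3ccccc3)cc1OCc1ccccc1)C(C(=O)C(F)(F)F)C2=O | intermediate (not isolated)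
11 | (2R)-5-(benzyloxy)-2-[2,4-bis(benzyloxy)phenyl]-3-diazo-4-oxo-3,4-dihydro-2H-chromene-8-carbonitrile | N#Cc1ccc(OCc2ccccc2)c2c1O[C@H](c1ccc(OCc3ccccc3)cc1OCc1ccccc1)C(=[N+]=[N-])C2=O | intermediate
12 | ketene, 4-(benzyloxy)-2-[2,4-bis(benzyloxy)phenyl]-3-(oxomethylidene)-2,3-dihydro-1-benzofuran-7-carbonitrile (C2 as in 11) | N#Cc1ccc(OCc2ccccc2)c2c1O[C@H](c1ccc(OCc3ccccc3)cc1OCc1ccccc1)C2=C=O | intermediate (not isolated)
13 | (2S,3S)-4-(benzyloxy)-2-[2,4-bis(benzyloxy)phenyl]-7-cyano-2,3-dihydro-1-benzofuran-3-carboxylic acid | N#Cc1ccc(OCc2ccccc2)c2c1O[C@H](c1ccc(OCc3ccccc3)cc1OCc1ccccc1)[C@H]2C(=O)O | intermediate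
14 | 1,3-bis(benzyloxy)-5-bromobenzene | Brc1cc(OCc2ccccc2)cc(OCc2ccccc2)c1 | starting material
15 | [3,5-bis(benzyloxy)phenyl]magnesium bromide | Br[Mg]c1cc(OCc2ccccc2)cc(OCc2ccccc2)c1 | intermediate (not isolated)
16 | [3,5-bis(benzyloxy)phenyl]zinc chloride | Cl[Zn]c1cc(OCc2ccccc2)cc(OCc2ccccc2)c1 | intermediate
17 | 4,5,6,7-tetrachloro-1,3-dioxoisoindolin-2-yl ester of 13 | N#Cc1ccc(OCc2ccccc2)c2c1O[C@H](c1ccc(OCc3ccccc3)cc1OCc1ccccc1)[C@H]2C(=O)ON1C(=O)c2c(Cl)c(Cl)c(Cl)c(Cl)c2C1=O | intermediate (not isolated)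
18 | (2S,3S)-4-(benzyloxy)-2-[2,4-bis(benzyloxy)phenyl]-3-[3,5-bis(benzyloxy)phenyl]-2,3-dihydro-1-benzofuran-7-carbonitrile | N#Cc1ccc(OCc2ccccc2)c2c1O[C@H](c1ccc(OCc3ccccc3)cc1OCc1ccccc1)[C@H]2c1cc(OCc2ccccc2)cc(OCc2ccccc2)c1 | intermediate
19 | aldimine of 20 (formed as the N-aluminium derivative, drawn as the NH imine) | N=Cc1ccc(OCc2ccccc2)c2c1O[C@H](c1ccc(OCc3ccccc3)cc1OCc1ccccc1)[C@H]2c1cc(OCc2ccccc2)cc(OCc2ccccc2)c1 | intermediate (not isolated)
20 | (2S,3S)-4-(benzyloxy)-2-[2,4-bis(benzyloxy)phenyl]-3-[3,5-bis(benzyloxy)phenyl]-2,3-dihydro-1-benzofuran-7-carbaldehyde | O=Cc1ccc(OCc2ccccc2)c2c1O[C@H](c1ccc(OCc3ccccc3)cc1OCc1ccccc1)[C@H]2c1cc(OCc2ccccc2)cc(OCc2ccccc2)c1 | intermediate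
21 | 5-bromobenzene-1,3-diol | Oc1cc(O)cc(Br)c1 | starting material
22 | 1-(2-bromo-4,6-dihydroxyphenyl)ethan-1-one | CC(=O)c1c(O)cc(O)cc1Br | intermediate
23 | 1-[4-(benzyloxy)-2-bromo-6-hydroxyphenyl]ethan-1-one | CC(=O)c1c(O)cc(OCc2ccccc2)cc1Br | intermediate
24 | (E)-1-[4-(benzyloxy)-2-bromo-6-hydroxyphenyl]-3-Ar*-prop-2-en-1-one | O=C(/C=C/c1ccc(OCc2ccccc2)c2c1O[C@H](c1ccc(OCc3ccccc3)cc1OCc1ccccc1)[C@H]2c1cc(OCc2ccccc2)cc(OCc2ccccc2)c1)c1c(O)cc(OCc2ccccc2)cc1Br | intermediate
25 | (2S)-7-(benzyloxy)-5-bromo-2-Ar*-2,3-dihydro-4H-chromen-4-one | O=C1C[C@@H](c2ccc(OCc3ccccc3)c3c2O[C@H](c2ccc(OCc4ccccc4)cc2OCc2ccccc2)[C@H]3c2cc(OCc3ccccc3)cc(OCc3ccccc3)c2)Oc2cc(OCc3ccccc3)cc(Br)c21 | intermediate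
26 | 3-(trifluoroacetyl) derivative of 25 (C3 epimers/enol) | O=C1C(C(=O)C(F)(F)F)[C@@H](c2ccc(OCc3ccccc3)c3c2O[C@H](c2ccc(OCc4ccccc4)cc2OCc2ccccc2)[C@H]3c2cc(OCc3ccccc3)cc(OCc3ccccc3)c2)Oc2cc(OCc3ccccc3)cc(Br)c21 | intermediate (not isolated)
27 | (2R)-7-(benzyloxy)-5-bromo-3-diazo-2-Ar*-2,3-dihydro-4H-chromen-4-one | O=C1C(=[N+]=[N-])[C@@H](c2ccc(OCc3ccccc3)c3c2O[C@H](c2ccc(OCc4ccccc4)cc2OCc2ccccc2)[C@H]3c2cc(OCc3ccccc3)cc(OCc3ccccc3)c2)Oc2cc(OCc3ccccc3)cc(Br)c21 | intermediate
28 | ketene, 6-(benzyloxy)-4-bromo-3-(oxomethylidene)-2-Ar*-2,3-dihydro-1-benzofuran (C2 as in 27) | O=C=C1c2c(Br)cc(OCc3ccccc3)cc2O[C@@H]1c1ccc(OCc2ccccc2)c2c1O[C@H](c1ccc(OCc3ccccc3)cc1OCc1ccccc1)[C@H]2c1cc(OCc2ccccc2)cc(OCc2ccccc2)c1 | intermediate (not isolated)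
29 | methyl (2S,3S)-6-(benzyloxy)-4-bromo-2-Ar*-2,3-dihydro-1-benzofuran-3-carboxylate | Brc1cc(OCc2ccccc2)cc2c1[C@H](C(=O)OC)[C@@H](c1ccc(OCc3ccccc3)c3c1O[C@H](c1ccc(OCc4ccccc4)cc1OCc1ccccc1)[C@H]3c1cc(OCc3ccccc3)cc(OCc3ccccc3)c1)O2 | intermediate
30 | 1-(benzyloxy)-4-ethenylbenzene | C=Cc1ccc(OCc2ccccc2)cc1 | starting material
31 | methyl (2S,3S)-6-(benzyloxy)-4-[(E)-2-[4-(benzyloxy)phenyl]ethenyl]-2-Ar*-2,3-dihydro-1-benzofuran-3-carboxylate | O(Cc1ccccc1)c1ccc(/C=C/c2cc(OCc4ccccc4)cc3c2[C@H](C(=O)OC)[C@@H](c2ccc(OCc4ccccc4)c4c2O[C@H](c2ccc(OCc5ccccc5)cc2OCc2ccccc2)[C@H]4c2cc(OCc4ccccc4)cc(OCc4ccccc4)c2)O3)cc1 | intermediate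
32 | (2S,3S)-6-(benzyloxy)-4-[(E)-2-[4-(benzyloxy)phenyl]ethenyl]-2-Ar*-2,3-dihydro-1-benzofuran-3-carboxylic acid | O(Cc1ccccc1)c1ccc(/C=C/c2cc(OCc4ccccc4)cc3c2[C@H](C(=O)O)[C@@H](c2ccc(OCc4ccccc4)c4c2O[C@H](c2ccc(OCc5ccccc5)cc2OCc2ccccc2)[C@H]4c2cc(OCc4ccccc4)cc(OCc4ccccc4)c2)O3)cc1 | intermediate
33 | 4,5,6,7-tetrachloro-1,3-dioxoisoindolin-2-yl ester of 32 | O(Cc1ccccc1)c1ccc(/C=C/c2cc(OCc4ccccc4)cc3c2[C@H](C(=O)ON2C(=O)c4c(Cl)c(Cl)c(Cl)c(Cl)c4C2=O)[C@@H](c2ccc(OCc4ccccc4)c4c2O[C@H](c2ccc(OCc5ccccc5)cc2OCc2ccccc2)[C@H]4c2cc(OCc4ccccc4)cc(OCc4ccccc4)c2)O3)cc1 | intermediate (not isolated)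
34 | (2S,3S)-6-(benzyloxy)-4-[(E)-2-[4-(benzyloxy)phenyl]ethenyl]-3-[3,5-bis(benzyloxy)phenyl]-2-Ar*-2,3-dihydro-1-benzofuran | O(Cc1ccccc1)c1ccc(/C=C/c2cc(OCc4ccccc4)cc3c2[C@H](c2cc(OCc4ccccc4)cc(OCc4ccccc4)c2)[C@@H](c2ccc(OCc4ccccc4)c4c2O[C@H](c2ccc(OCc5ccccc5)cc2OCc2ccccc2)[C@H]4c2cc(OCc4ccccc4)cc(OCc4ccccc4)c2)O3)cc1 | intermediate
35 | (2S,3S)-2-[(2S,3S)-2-(2,4-dihydroxyphenyl)-3-(3,5-dihydroxyphenyl)-4-hydroxy-2,3-dihydro-1-benzofuran-7-yl]-3-(3,5-dihydroxyphenyl)-4-[(E)-2-(4-hydroxyphenyl)ethenyl]-2,3-dihydro-1-benzofuran-6-ol | Oc1ccc(/C=C/c2cc(O)cc3c2[C@H](c2cc(O)cc(O)c2)[C@@H](c2ccc(O)c4c2O[C@H](c2ccc(O)cc2O)[C@H]4c2cc(O)cc(O)c2)O3)cc1 | target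

## Step count and risks

Total step count: 21. Longest linear sequence: 18 steps (steps 1–8, 10, 11, 14–21). Steps 9, 12 and 13 are side branches.

The three steps most likely to fail:

**Step 17 (key step).** Hydrogen shift from C2 to the carbene carbon (giving the flavone and destroying C2) or O–H insertion into methanol may outrun the aryl migration. The fallback sets out from flavanone 25, bypasses 27 and comes back at ester 29. It is an oxidative ring contraction with trivalent iodine: PhI(OAc)2, HC(OMe)3, catalytic H2SO4, MeOH/CH2Cl2, 0 °C → rt. The enol ether of 25 is iodinated at C3, and the same ring A carbon shifts from C4 to C3 as iodobenzene leaves, the former carbonyl carbon ending as the methyl ester. Either C3 epimer of 29 serves. This is a known reaction of flavanones; its own hazards are competing 2→3 shift of the C2 aryl group and the acidic medium. It makes no compound outside the list (F0).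

**Step 20 (the same coupling is used in step 10).** The benzylic C3 radical may dimerise or open the ring by loss of the aryloxyl group before nickel captures it, or the arylzinc reagent may be consumed unproductively. The fallback sets out from acid 32 and bromide 14 and comes back at 34. The redox-active ester 33 is isolated. Bromide 14 is converted by copper-catalysed aromatic Finkelstein exchange (CuI, N,N'-dimethylethylenediamine, NaI, dioxane, 110 °C) into 1,3-bis(benzyloxy)-5-iodobenzene F1. The two electrophiles are then joined by reductive cross-electrophile decarboxylative arylation (NiBr2(dme), 4,4'-di-tert-butyl-2,2'-bipyridine, Zn dust, DMA, rt). Here the radical meets an arylnickel halide formed by oxidative addition, and no organozinc nucleophile is needed. The same detour from 17 gives 18.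

**Step 6.** The enantioselectivity of the oxa-Michael closure of a simple 2'-hydroxychalcone may be insufficient, through uncatalysed closure or through reversible ring opening of the acidic cyanophenol. In step 15 the same weakness only produces separable diastereomers; here it lowers the optical purity of everything that follows. The fallback sets out from acetophenone 6 and comes back at flavanone 9. Condensation with Me2NCH(OMe)2 (toluene, 100 °C) gives the enaminone (E)-4-(benzyloxy)-3-[3-(dimethylamino)prop-2-enoyl]-2-hydroxybenzonitrile F2. Acid (HCl, CH2Cl2, rt) closes it to the chromone 5-(benzyloxy)-4-oxo-4H-chromene-8-carbonitrile F3. Rhodium-catalysed asymmetric 1,4-addition of commercial 2,4-bis(benzyloxy)phenylboronic acid ([Rh(OH)(cod)]2 with a chiral diene or bisphosphine ligand, aqueous dioxane, 40–60 °C; ligand enantiomer chosen for 2S) then gives 9. Here the C2 stereocentre is set by carbon–carbon bond formation instead of by the reversible carbon–oxygen closure.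

## Further compounds

F0 | step 17 | none | none
F1 | step 20 | 1,3-bis(benzyloxy)-5-iodobenzene | Ic1cc(OCc2ccccc2)cc(OCc2ccccc2)c1
F2 | step 6 | (E)-4-(benzyloxy)-3-[3-(dimethylamino)prop-2-enoyl]-2-hydroxybenzonitrile | CN(C)/C=C/C(=O)c1c(OCc2ccccc2)ccc(C#N)c1O
F3 | step 6 | 5-(benzyloxy)-4-oxo-4H-chromene-8-carbonitrile | N#Cc1ccc(OCc2ccccc2)c2c1OC=CC2=O
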